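The numbers in the tables are calculated with constants of no real substance; noise was put on by code.

The reading comes at 3.0 min, and the meeting asked what will stand in blue and grey by then.

| flask | starting material | coupling partner | remark | time |
|---|---|---|---|---|
| south | 0.30 M | 1.5 equiv | run made earlier |  |
| south-west | 0.30 M | 4.1 equiv | run made earlier |  |
| blue | 0.30 M | 1.10 equiv |  | 3.0 min |
| grey | 0.30 M | 2.60 equiv |  | 3.0 min |

| run | time / s | starting material / % | isomer of the product / % | target / % |
|---|---|---|---|---|
| south | 10.0 | 92.3 | 0 | 6.4 |
| south | 25.0 | 86.1 | 0.1 | 13.0 |
| south | 40.0 | 79.3 | 2.1 | 17.3 |
| south | 60.0 | 71.1 | 4.2 | 26.2 |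
| south | 90.0 | 63.6 | 5.7 | 27.4 |
| south | 120 | 56.4 | 11.3 | 29.2 |
| south-west | 10.0 | 85.4 | 1.3 | 14.2 |
| south-west | 25.0 | 68.3 | 3.0 | 31.0 |
| south-west | 40.0 | 56.0 | 5.0 | 39.9 |
| south-west | 60.0 | 45.8 | 6.8 | 44.9 |
| south-west | 90.0 | 34.4 | 16.8 | 50.9 |
| south-west | 120 | 27.5 | 21.8 | 50.9 |

(each reading ± 1 percentage point)

1. which of these there is most of at the end, counted by the starting material in it, blue (starting material / target / isomer of the product)
2. which of these there is most of at the end, counted by the starting material in it, grey (starting material / target / isomer of the product)
3. how much there is at the end of the one of these that leads, in percent of the starting material charged: blue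
4. how much there is at the end of the one of these that leads, in percent of the starting material charged: grey

- the analysis behind the earlier runs scatters by 1 percentage point, standard deviation

Minutes. One member opened with the south-west run. Its starting material fell with a pseudo-first-order constant of 0.0153 s⁻¹ over the first 25.0 s. Between 40.0 s and 120 s, she reported, the isomer of the product grew at 0.00463 s⁻¹ per unit of target.

Another member proposed a load: the fraction of starting material, times the equivalents of coupling partner left, over the fraction of target. Making goes with the first constant per equivalent charged, and using up goes with the second per unit of target. So, he argued, target grows above the level where the two meet and falls below it. He put this crossing load at 1.24 equiv, for flasks at 0.30 M. The chair warned that the constant comes from early readings, so the level is rough.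

The meeting then matched flasks by partner charge times time. The last south-west reading corresponds to 3.15 min in grey. It suggests 27.5 % of starting material at that moment. Taking target to sit at the crossing load, with partner spent one for one, the estimate for target is 41.5 %. So the chair expected more target than starting material in grey. The last south reading corresponds to 2.73 min in blue. It suggests 56.4 % of starting material against an estimate, reckoned the same way, of 30.1 % of target, so the chair expected more starting material than target in blue.

The forecast named starting material at 57 % for blue and target at 41 % for grey, the target “having just passed its maximum”.

Blue gives starting material at 58.1 %, and grey gives target at 41.9 %.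

    starting material + coupling partner → target, rate k1*[starting material]^1.5*[coupling partner] (k = 0.0270 M⁻¹·⁵ s⁻¹)
    target ⇌ isomer of the product (K = 2.10, k = 0.00520 s⁻¹)
    coupling partner → decomposed reagent (k = 7.80 × 10⁻⁴ s⁻¹)

In grey, target is made 3.46 times as fast as it is used up at 0.747 min, each step taken net. At 3.00 min that ratio is 0.832, which is below one, so grey has crossed. Grey's load at the end is 1.21 equiv, beside the crossing load of 1.24 equiv. A further flask like grey, but with 1.00 equiv of coupling partner, ends with 60.9 % of its starting material and 51.0 % of its partner. With the crossing load these give 25.0 % of target, and that flask holds 24.8 %.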